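**Plan**
- Retrosynthesis: the flavone goes back, by adjusting ring C (C4 ketone, C2=C3) and unveiling O5/O7, to chroman-5-ol 14; ring A of 14 is cut at C4a–C5 to give cyclobutenone 11.
- 11 is cut at C8–C8a into dimethyl squarate and a C6-lithiated dihydropyran; ring C is cut at O1–C2 and C3–C4 into the acetonide of 5-hydroxyvanillin and Danishefsky's diene.
- Enabling feature: ring A bears oxygen on C5, C6, C7, C8 and C8a. C5–C8 map onto the four squarate carbons, and C8a=C4a is the enol ether alkene of ring C, with hydrogen on C4a.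
- Forward order: ring C (hetero-Diels–Alder), attachment of the four-membered ring, ring A by thermal ring expansion, then oxidation of ring C to the pyranone.
- O5 is held as a MOM ether so that O7, the only methyl ether para to the C4 carbonyl, can be freed by SN2 demethylation.
- Stereochemistry: the target is achiral; the cis C2/C4 relation from the Luche reduction is transient and is erased in steps 9 and 10.

Key step: step 6

Remark: Ar = 7-methoxy-2,2-dimethyl-1,3-benzodioxol-5-yl. All chiral intermediates are racemic (one enantiomer drawn), and 10 and 11 are used as mixtures of epimers at the cyclobutenone carbon, which has no consequence.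

Step 1
Reactants: 1 5-hydroxyvanillin (3,4-dihydroxy-5-methoxybenzaldehyde)
Product: 2 7-methoxy-2,2-dimethyl-1,3-benzodioxole-5-carbaldehyde (ArCHO)
Conditions: 2,2-dimethoxypropane, p-TsOH (cat.), toluene, reflux, 4 Å MS (Soxhlet)
Reagents that add atoms: 2,2-dimethoxypropane, COC(C)(C)OC
Why: Acid-catalysed transketalisation of the catechol (acetonide formation) is driven by removal of methanol, and any aldehyde dimethyl acetal formed on the way reverts on aqueous work-up.

Step 2
Reactants: 2 ArCHO; 3 Danishefsky's diene ((E)-1-methoxy-3-(trimethylsilyloxy)buta-1,3-diene)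
Product: 5 2-Ar-2,3-dihydro-4H-pyran-4-one (racemic), via silyl enol ether cycloadduct 4 (not isolated)
Conditions: ZnCl2, THF, rt; then TFA (cat.), CH2Cl2, 0 °C, aqueous work-up
Reagents that add atoms: none
Why: The ZnCl2-promoted hetero-Diels–Alder reaction of an aromatic aldehyde with Danishefsky's diene, followed by acid-induced loss of methanol and of the silyl group, is the standard route to 2-aryl-2,3-dihydro-4H-pyran-4-ones, and the single stereocentre forms as a racemate.

Step 3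
Reactants: 5 2-Ar-2,3-dihydro-4H-pyran-4-one
Product: 6 cis-2-Ar-3,4-dihydro-2H-pyran-4-ol (racemic; 2R,4R enantiomer drawn)
Conditions: NaBH4, CeCl3·7H2O, MeOH, −78 → −40 °C
Reagents that add atoms: none
Why: Luche reduction delivers hydride 1,2 to the vinylogous ester carbonyl along the axial trajectory of the half-chair that holds the aryl group pseudo-equatorial, so the C4 carbinol is set cis to C2 by substrate control.

Step 4
Reactants: 6 cis-2-Ar-3,4-dihydro-2H-pyran-4-ol
Product: 7 cis-2-Ar-4-(triisopropylsilyloxy)-3,4-dihydro-2H-pyran (racemic)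
Conditions: TIPSCl, imidazole, DMAP (cat.), DMF, rt
Reagents that add atoms: chlorotriisopropylsilane (TIPSCl), CC(C)[Si](Cl)(C(C)C)C(C)C
Why: Imidazole-mediated silylation of the secondary allylic alcohol proceeds without acid, and the TIPS group is chosen because it has no Si–CH3 protons that t-BuLi could remove in step 5.

Step 5
Reactants: 7 cis-2-Ar-4-(triisopropylsilyloxy)-3,4-dihydro-2H-pyran; 8 dimethyl squarate (3,4-dimethoxycyclobut-3-ene-1,2-dione)
Product: 11 4-[cis-2-Ar-4-(triisopropylsilyloxy)-3,4-dihydro-2H-pyran-6-yl]-2,3,4-trimethoxycyclobut-2-en-1-one (racemic; both epimers at the cyclobutenone carbon), via vinyllithium 9 (not isolated), via lithium alkoxide 10 (not isolated)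
Conditions: t-BuLi (1.1 equiv), THF, −78 → 0 °C; cannulate into 8, THF, −78 °C; MeOTf, −78 → 0 °C
Reagents that add atoms: methyl trifluoromethanesulfonate (MeOTf), COS(=O)(=O)C(F)(F)F
Why: Lithiation of the alpha-alkoxyvinyl C6–H with t-BuLi follows the practice for silyl-protected glycals, the vinyllithium adds 1,2 to one squarate carbonyl under inverse addition (forming C8–C8a), and MeOTf O-methylates the tertiary lithium alkoxide in the same flask; the new quaternary centre forms without control and disappears in step 6.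

Step 6
Reactants: 11 4-[cis-2-Ar-4-(triisopropylsilyloxy)-3,4-dihydro-2H-pyran-6-yl]-2,3,4-trimethoxycyclobut-2-en-1-one
Product: 14 cis-6,7,8-trimethoxy-2-Ar-4-(triisopropylsilyloxy)chroman-5-ol (racemic; 2R,4R enantiomer drawn), via dienylketene 12 (not isolated), via cyclohexadienone 13 (not isolated)
Conditions: toluene (degassed), 110 °C
Reagents that add atoms: none
Why: Heating opens the cyclobutenone by a conrotatory 4π electrocyclic reaction in which the methoxy donor on the quaternary carbon rotates outward and the dihydropyranyl group inward, so the (Z)-dienylketene 12 holds the ketene carbon next to the pyran C5–H carbon. A thermally allowed disrotatory 6π electrocyclisation then forms the C4a–C5 bond and closes ring A as a six-membered carbocycle, and dienone 13 enolises to the phenol because C4a still carries hydrogen. The closest known reaction type is the thermal ring expansion of squarate-derived 4-alkenyl-4-alkoxycyclobutenones to highly oxygenated phenols (Moore rearrangement). No new stereocentre remains, since C4a becomes aromatic and the cis C2/C4 relation is only carried along. The step needs torquoselectivity and a single regiochemistry, and the substrate secures both: the methoxy group dictates outward rotation and the only alkene terminus within reach is C5 of the pyran, so the ketene oxygen becomes O5, the squarate oxygens become O6, O7 and O8, and the pyran oxygen sits on C8a.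

Step 7
Reactants: 14 cis-6,7,8-trimethoxy-2-Ar-4-(triisopropylsilyloxy)chroman-5-ol
Product: 15 cis-6,7,8-trimethoxy-5-(methoxymethoxy)-2-Ar-4-(triisopropylsilyloxy)chroman (racemic)
Conditions: NaH, MOMCl, THF/DMF, 0 °C → rt
Reagents that add atoms: chloromethyl methyl ether (MOMCl), COCCl
Why: Williamson alkylation of the sodium phenoxide caps the electron-rich para-methoxyphenol before the oxidations of steps 9 and 10 and keeps ring A uncharged in step 11.

Step 8
Reactants: 15 cis-6,7,8-trimethoxy-5-(methoxymethoxy)-2-Ar-4-(triisopropylsilyloxy)chroman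
Product: 16 cis-6,7,8-trimethoxy-5-(methoxymethoxy)-2-Ar-chroman-4-ol (racemic)
Conditions: TBAF, THF, rt
Reagents that add atoms: none
Why: Fluoride-mediated desilylation frees the benzylic alcohol under basic conditions that the MOM ether, the acetonide and the methyl ethers tolerate.

Step 9
Reactants: 16 cis-6,7,8-trimethoxy-5-(methoxymethoxy)-2-Ar-chroman-4-ol
Product: 17 6,7,8-trimethoxy-5-(methoxymethoxy)-2-Ar-chroman-4-one (racemic flavanone)
Conditions: Dess–Martin periodinane, CH2Cl2, 0 °C → rt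
Reagents that add atoms: none
Why: Dess–Martin oxidation of a secondary benzylic alcohol to the aryl ketone is reliable here because every phenol is capped, and it removes the C4 stereocentre.

Step 10
Reactants: 17 6,7,8-trimethoxy-5-(methoxymethoxy)-2-Ar-chroman-4-one
Product: 18 6,7,8-trimethoxy-5-(methoxymethoxy)-2-Ar-4H-chromen-4-one
Conditions: DDQ, 1,4-dioxane, 100 °C
Reagents that add atoms: none
Why: DDQ dehydrogenation of flavanones to flavones proceeds by hydride abstraction from C2, which the ring oxygen and the electron-rich aryl group favour, under neutral conditions that spare the acetals; it erases the last stereocentre.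

Step 11
Reactants: 18 6,7,8-trimethoxy-5-(methoxymethoxy)-2-Ar-4H-chromen-4-one
Product: 19 7-hydroxy-6,8-dimethoxy-5-(methoxymethoxy)-2-Ar-4H-chromen-4-one
Conditions: NaSEt, DMF, 90–100 °C; dilute HCl work-up
Reagents that add atoms: none
Why: Thiolate SN2 demethylation selects the O7 methyl because its phenoxide is the only one conjugated para to the C4 carbonyl and it lies between two methoxy groups (the 3,4,5-trimethoxybenzoyl pattern, known for selective 4-O-demethylation), while the 6-, 8- and 5'-methyl ethers are unactivated and the acetals are inert to nucleophiles.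

Step 12
Reactants: 19 7-hydroxy-6,8-dimethoxy-5-(methoxymethoxy)-2-Ar-4H-chromen-4-one
Product: 20 5,7,3',4'-tetrahydroxy-6,8,5'-trimethoxyflavone
Conditions: TFA/H2O (9:1), rt
Reagents that add atoms: none
Why: Aqueous acid hydrolyses the MOM acetal and the catechol isopropylidene ketal together, while aryl methyl ethers and the flavone core are stable to these conditions.

**Compound list**
1 | 5-hydroxyvanillin (3,4-dihydroxy-5-methoxybenzaldehyde) | COc1cc(C=O)cc(O)c1O | starting material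
2 | 7-methoxy-2,2-dimethyl-1,3-benzodioxole-5-carbaldehyde | COc1cc(C=O)cc2OC(C)(C)Oc12 | intermediate
3 | Danishefsky's diene | CO/C=C/C(=C)O[Si](C)(C)C | starting material
4 | 2-methoxy-6-Ar-4-(trimethylsilyloxy)-5,6-dihydro-2H-pyran (diastereomer mixture, not isolated) | COC1C=C(O[Si](C)(C)C)CC(c2cc(OC)c3OC(C)(C)Oc3c2)O1 | intermediate
5 | 2-Ar-2,3-dihydro-4H-pyran-4-one (racemic) | O=C1C=COC(c2cc(OC)c3OC(C)(C)Oc3c2)C1 | intermediate
6 | cis-2-Ar-3,4-dihydro-2H-pyran-4-ol (racemic) | C1=C[C@H](O)C[C@H](c2cc(OC)c3OC(C)(C)Oc3c2)O1 | intermediate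
7 | cis-2-Ar-4-(triisopropylsilyloxy)-3,4-dihydro-2H-pyran (racemic) | C1=C[C@H](O[Si](C(C)C)(C(C)C)C(C)C)C[C@H](c2cc(OC)c3OC(C)(C)Oc3c2)O1 | intermediate
8 | dimethyl squarate | COC1=C(OC)C(=O)C1=O | starting material
9 | cis-2-Ar-6-lithio-4-(triisopropylsilyloxy)-3,4-dihydro-2H-pyran (not isolated) | [Li]C1=C[C@H](O[Si](C(C)C)(C(C)C)C(C)C)C[C@H](c2cc(OC)c3OC(C)(C)Oc3c2)O1 | intermediate
10 | lithium 1-[cis-2-Ar-4-(triisopropylsilyloxy)-3,4-dihydro-2H-pyran-6-yl]-2,3-dimethoxy-4-oxocyclobut-2-en-1-olate (not isolated) | [Li]OC1(C2=C[C@H](O[Si](C(C)C)(C(C)C)C(C)C)C[C@H](c3cc(OC)c4OC(C)(C)Oc4c3)O2)C(=O)C(OC)=C1OC | intermediate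
11 | 4-[cis-2-Ar-4-(triisopropylsilyloxy)-3,4-dihydro-2H-pyran-6-yl]-2,3,4-trimethoxycyclobut-2-en-1-one (racemic, epimers at the cyclobutenone carbon) | COC1(C2=C[C@H](O[Si](C(C)C)(C(C)C)C(C)C)C[C@H](c3cc(OC)c4OC(C)(C)Oc4c3)O2)C(=O)C(OC)=C1OC | intermediate
12 | (Z)-2,3,4-trimethoxy-4-[cis-2-Ar-4-(triisopropylsilyloxy)-3,4-dihydro-2H-pyran-6-yl]buta-1,3-dien-1-one (not isolated) | O=C=C(OC)/C(OC)=C(/OC)C1=C[C@H](O[Si](C(C)C)(C(C)C)C(C)C)C[C@H](c2cc(OC)c3OC(C)(C)Oc3c2)O1 | intermediate
13 | 6,7,8-trimethoxy-2-Ar-4-(triisopropylsilyloxy)-2,3,4,4a-tetrahydro-5H-chromen-5-one (2,4-cis, not isolated) | O=C1C(OC)=C(OC)C(OC)=C2O[C@@H](c3cc(OC)c4OC(C)(C)Oc4c3)C[C@@H](O[Si](C(C)C)(C(C)C)C(C)C)C12 | intermediate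
14 | cis-6,7,8-trimethoxy-2-Ar-4-(triisopropylsilyloxy)chroman-5-ol (racemic) | COc1c(OC)c(OC)c2O[C@@H](c3cc(OC)c4OC(C)(C)Oc4c3)C[C@@H](O[Si](C(C)C)(C(C)C)C(C)C)c2c1O | intermediate
15 | cis-6,7,8-trimethoxy-5-(methoxymethoxy)-2-Ar-4-(triisopropylsilyloxy)chroman (racemic) | COCOc1c(OC)c(OC)c(OC)c2O[C@@H](c3cc(OC)c4OC(C)(C)Oc4c3)C[C@@H](O[Si](C(C)C)(C(C)C)C(C)C)c12 | intermediate
16 | cis-6,7,8-trimethoxy-5-(methoxymethoxy)-2-Ar-chroman-4-ol (racemic) | COCOc1c(OC)c(OC)c(OC)c2O[C@@H](c3cc(OC)c4OC(C)(C)Oc4c3)C[C@@H](O)c12 | intermediate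
17 | 6,7,8-trimethoxy-5-(methoxymethoxy)-2-Ar-chroman-4-one (racemic) | COCOc1c(OC)c(OC)c(OC)c2OC(c3cc(OC)c4OC(C)(C)Oc4c3)CC(=O)c12 | intermediate
18 | 6,7,8-trimethoxy-5-(methoxymethoxy)-2-Ar-4H-chromen-4-one | COCOc1c(OC)c(OC)c(OC)c2oc(-c3cc(OC)c4OC(C)(C)Oc4c3)cc(=O)c12 | intermediate
19 | 7-hydroxy-6,8-dimethoxy-5-(methoxymethoxy)-2-Ar-4H-chromen-4-one | COCOc1c(OC)c(O)c(OC)c2oc(-c3cc(OC)c4OC(C)(C)Oc4c3)cc(=O)c12 | intermediate
20 | 5,7,3',4'-tetrahydroxy-6,8,5'-trimethoxyflavone | COc1cc(-c2cc(=O)c3c(O)c(OC)c(O)c(OC)c3o2)cc(O)c1O | target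

**Count and risks**
Total step count: 12. Longest linear sequence: 12 steps (1 → 20).

Step 5. t-BuLi may remove the benzylic C2–H or a ring B proton in competition with the vinylic C6–H, the organolithium may add twice to the squarate, or the alkoxide may be methylated incompletely. The fallback sets out from 7 and returns at 9. Benzenesulfinic acid is added across the enol ether (CH2Cl2, rt) to give 2-Ar-6-(phenylsulfonyl)-4-(triisopropylsilyloxy)tetrahydro-2H-pyran F1. Its alpha-sulfonyl proton, far more acidic than any other C–H, is removed with n-BuLi (THF, −78 °C) and the anion is trapped with Bu3SnCl to give 2-Ar-6-(phenylsulfonyl)-6-(tributylstannyl)-4-(triisopropylsilyloxy)tetrahydro-2H-pyran F2. Warming with iPr2NEt (CHCl3, 60 °C) eliminates sulfinate to give cis-2-Ar-6-(tributylstannyl)-4-(triisopropylsilyloxy)-3,4-dihydro-2H-pyran F3. Tin–lithium exchange with n-BuLi (THF, −78 °C) then gives vinyllithium 9 free of competing deprotonation, and squarate addition and MeOTf quench follow as in step 5.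

Step 6. After aromatisation the free ortho-phenol can assist ionisation of the benzylic silyl ether (loss of silanol through an ortho-quinone methide) at 110 °C or on silica, and the electron-rich phenol can oxidise on handling. The fallback sets out from 11 and returns at 17, with ring C brought to the ketone level before the ring expansion. Buffered desilylation (TBAF, AcOH, THF) gives 4-(cis-2-Ar-4-hydroxy-3,4-dihydro-2H-pyran-6-yl)-2,3,4-trimethoxycyclobut-2-en-1-one F4. MnO2 (CH2Cl2) oxidises the allylic alcohol to 2,3,4-trimethoxy-4-(2-Ar-4-oxo-3,4-dihydro-2H-pyran-6-yl)cyclobut-2-en-1-one F5. The same thermal ring expansion (toluene, 110 °C), now closing onto the alpha-carbon of the vinylogous ester, gives 5-hydroxy-6,7,8-trimethoxy-2-Ar-chroman-4-one F6, whose phenol is hydrogen-bonded to the ketone and has no leaving group at C4. MOMCl with iPr2NEt (CH2Cl2) then gives 17.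

Step 11. The thiolate may add to C2 of the chromone and open ring C, or cleave a second methyl ether or the MOM group, so that clean unveiling of O7 alone is lost. The fallback sets out from 7 and returns at 19, placing hydrogenolysable groups on O6 and O7 and differentiating them by acidity instead of by demethylation.
- Squaric acid and benzyl alcohol (toluene, Dean–Stark) give dibenzyl squarate F7.
- Vinyllithium 9 (from 7 as in step 5) is added to F7 and the alkoxide is quenched with MeOTf to give 2,3-bis(benzyloxy)-4-methoxy-4-[cis-2-Ar-4-(triisopropylsilyloxy)-3,4-dihydro-2H-pyran-6-yl]cyclobut-2-en-1-one F8.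
- Thermolysis (toluene, 110 °C) gives cis-6,7-bis(benzyloxy)-8-methoxy-2-Ar-4-(triisopropylsilyloxy)chroman-5-ol F9.
- NaH and MOMCl give cis-6,7-bis(benzyloxy)-8-methoxy-5-(methoxymethoxy)-2-Ar-4-(triisopropylsilyloxy)chroman F10.
- TBAF gives cis-6,7-bis(benzyloxy)-8-methoxy-5-(methoxymethoxy)-2-Ar-chroman-4-ol F11.
- Dess–Martin oxidation gives 6,7-bis(benzyloxy)-8-methoxy-5-(methoxymethoxy)-2-Ar-chroman-4-one F12.
- DDQ (dioxane, 100 °C) gives 6,7-bis(benzyloxy)-8-methoxy-5-(methoxymethoxy)-2-Ar-4H-chromen-4-one F13.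
- Hydrogenolysis (H2, Pd/C, EtOAc) gives 6,7-dihydroxy-8-methoxy-5-(methoxymethoxy)-2-Ar-4H-chromen-4-one F14.
- One equivalent of BnBr with K2CO3 (DMF, rt) alkylates the more acidic hydroxyl para to the C4 carbonyl to give 7-(benzyloxy)-6-hydroxy-8-methoxy-5-(methoxymethoxy)-2-Ar-4H-chromen-4-one F15.
- MeI with K2CO3 (acetone) gives 7-(benzyloxy)-6,8-dimethoxy-5-(methoxymethoxy)-2-Ar-4H-chromen-4-one F16.
- A second hydrogenolysis (H2, Pd/C) gives 19.

**Further compounds**
F1 | step 5 | 2-Ar-6-(phenylsulfonyl)-4-(triisopropylsilyloxy)tetrahydro-2H-pyran (2,4-cis) | O=S(=O)(c1ccccc1)C1C[C@H](O[Si](C(C)C)(C(C)C)C(C)C)C[C@H](c2cc(OC)c3OC(C)(C)Oc3c2)O1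
F2 | step 5 | 2-Ar-6-(phenylsulfonyl)-6-(tributylstannyl)-4-(triisopropylsilyloxy)tetrahydro-2H-pyran (2,4-cis) | CCCC[Sn](CCCC)(CCCC)C1(S(=O)(=O)c2ccccc2)C[C@H](O[Si](C(C)C)(C(C)C)C(C)C)C[C@H](c2cc(OC)c3OC(C)(C)Oc3c2)O1
F3 | step 5 | cis-2-Ar-6-(tributylstannyl)-4-(triisopropylsilyloxy)-3,4-dihydro-2H-pyran | CCCC[Sn](CCCC)(CCCC)C1=C[C@H](O[Si](C(C)C)(C(C)C)C(C)C)C[C@H](c2cc(OC)c3OC(C)(C)Oc3c2)O1
F4 | step 6 | 4-(cis-2-Ar-4-hydroxy-3,4-dihydro-2H-pyran-6-yl)-2,3,4-trimethoxycyclobut-2-en-1-one | COC1(C2=C[C@H](O)C[C@H](c3cc(OC)c4OC(C)(C)Oc4c3)O2)C(=O)C(OC)=C1OC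
F5 | step 6 | 2,3,4-trimethoxy-4-(2-Ar-4-oxo-3,4-dihydro-2H-pyran-6-yl)cyclobut-2-en-1-one | COC1(C2=CC(=O)CC(c3cc(OC)c4OC(C)(C)Oc4c3)O2)C(=O)C(OC)=C1OC
F6 | step 6 | 5-hydroxy-6,7,8-trimethoxy-2-Ar-chroman-4-one | COc1c(OC)c(OC)c2OC(c3cc(OC)c4OC(C)(C)Oc4c3)CC(=O)c2c1O
F7 | step 11 | dibenzyl squarate (3,4-bis(benzyloxy)cyclobut-3-ene-1,2-dione) | O=C1C(=O)C(OCc2ccccc2)=C1OCc1ccccc1
F8 | step 11 | 2,3-bis(benzyloxy)-4-methoxy-4-[cis-2-Ar-4-(triisopropylsilyloxy)-3,4-dihydro-2H-pyran-6-yl]cyclobut-2-en-1-one | COC1(C2=C[C@H](O[Si](C(C)C)(C(C)C)C(C)C)C[C@H](c3cc(OC)c4OC(C)(C)Oc4c3)O2)C(=O)C(OCc2ccccc2)=C1OCc1ccccc1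
F9 | step 11 | cis-6,7-bis(benzyloxy)-8-methoxy-2-Ar-4-(triisopropylsilyloxy)chroman-5-ol | C(Oc1c(OCc2ccccc2)c(OC)c2O[C@@H](c3cc(OC)c4OC(C)(C)Oc4c3)C[C@@H](O[Si](C(C)C)(C(C)C)C(C)C)c2c1O)c1ccccc1
F10 | step 11 | cis-6,7-bis(benzyloxy)-8-methoxy-5-(methoxymethoxy)-2-Ar-4-(triisopropylsilyloxy)chroman | COCOc1c(OCc2ccccc2)c(OCc2ccccc2)c(OC)c2O[C@@H](c3cc(OC)c4OC(C)(C)Oc4c3)C[C@@H](O[Si](C(C)C)(C(C)C)C(C)C)c12
F11 | step 11 | cis-6,7-bis(benzyloxy)-8-methoxy-5-(methoxymethoxy)-2-Ar-chroman-4-ol | COCOc1c(OCc2ccccc2)c(OCc2ccccc2)c(OC)c2O[C@@H](c3cc(OC)c4OC(C)(C)Oc4c3)C[C@@H](O)c12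
F12 | step 11 | 6,7-bis(benzyloxy)-8-methoxy-5-(methoxymethoxy)-2-Ar-chroman-4-one | COCOc1c(OCc2ccccc2)c(OCc2ccccc2)c(OC)c2OC(c3cc(OC)c4OC(C)(C)Oc4c3)CC(=O)c12
F13 | step 11 | 6,7-bis(benzyloxy)-8-methoxy-5-(methoxymethoxy)-2-Ar-4H-chromen-4-one | COCOc1c(OCc2ccccc2)c(OCc2ccccc2)c(OC)c2oc(-c3cc(OC)c4OC(C)(C)Oc4c3)cc(=O)c12
F14 | step 11 | 6,7-dihydroxy-8-methoxy-5-(methoxymethoxy)-2-Ar-4H-chromen-4-one | COCOc1c(O)c(O)c(OC)c2oc(-c3cc(OC)c4OC(C)(C)Oc4c3)cc(=O)c12
F15 | step 11 | 7-(benzyloxy)-6-hydroxy-8-methoxy-5-(methoxymethoxy)-2-Ar-4H-chromen-4-one | COCOc1c(O)c(OCc2ccccc2)c(OC)c2oc(-c3cc(OC)c4OC(C)(C)Oc4c3)cc(=O)c12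
F16 | step 11 | 7-(benzyloxy)-6,8-dimethoxy-5-(methoxymethoxy)-2-Ar-4H-chromen-4-one | COCOc1c(OC)c(OCc2ccccc2)c(OC)c2oc(-c3cc(OC)c4OC(C)(C)Oc4c3)cc(=O)c12
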